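**Plan**

1. Cuts (eremophilane numbering: ring A = C1–C5/C10 with the ketone at C2, methyls on C4 and C5; ring B = C5–C10 with isopropenyl on C7, OAc on C8, OTig on C9; β = face of the C5 methyl): the two ester C–O bonds, then C7–isopropenyl, then C1 out of ring A, then C5–C6 and C9–C10, then the cyclopentenone C=C and the bond from C4 to the future C5.
2. Enabling feature: in ring A the carbonyl C2 sits between two CH2 groups (C1, C3) and one carbon away from the ring-fusion methine C10. Deleting C1 puts C2 directly on C10, so C5=C10 becomes the enone double bond of 3,4-dimethylcyclopent-2-enone and ring B can be added by cycloaddition.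
3. Forward order: acyclic Weinreb amide → cyclopentenone (ring A as a five-membered ring) → ring B by Diels–Alder with a 1-silyloxydiene → ring A enlarged 5→6 by a β-oxido carbenoid 1,2-shift of C10 → ring B functionalised (epoxide, isopropenyl, two esters).
4. Stereochemistry: C4 from Rh/BINAP conjugate addition; C5, C10 and C9 from the Diels–Alder (anti to the C4 methyl, cis fusion, endo); C10 retained in the shift; C8 by OH-directed epoxidation; C7 by anti (trans-diaxial) epoxide opening.

Key step: step 7

Remark: the carbinol configuration of 13 is left undefined in its SMILES because that centre is destroyed in step 7; amide 1 is taken as purchasable (otherwise one step from crotonyl chloride).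

**Route**

Step 1
Reactants: 1 (E)-N-methoxy-N-methylbut-2-enamide; 2 isopropenylboronic acid pinacol ester
Product: 3 (S)-N-methoxy-N,3,4-trimethylpent-4-enamide
Conditions: [Rh(cod)Cl]2 (2.5 mol %), (R)-BINAP (6 mol %; (S)-BINAP if the facial sense proves opposite), KOH (0.5 equiv), dioxane/H2O 10:1, 80 °C
Reagents that add atoms: 2 isopropenylboronic acid pinacol ester, CC(=C)B1OC(C)(C)C(C)(C)O1
Why: Rhodium-catalysed asymmetric conjugate addition (Hayashi–Miyaura reaction) of an alkenylboron reagent to an (E)-β-methyl enoyl acceptor is precedented for unsaturated amides including Weinreb amides, and the binaphthyl ligand shields one face of the enoyl unit during carborhodation, which should set the new stereocentre (S), the future C4.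

Step 2
Reactants: 3 (S)-N-methoxy-N,3,4-trimethylpent-4-enamide; 4 vinylmagnesium bromide
Product: 6 (S)-5,6-dimethylhepta-1,6-dien-3-one, via chelated tetrahedral adduct 5 (not isolated)
Conditions: CH2=CHMgBr (1.3 equiv), THF, −78 → 0 °C; inverse quench into cold 1 M HCl
Reagents that add atoms: 4 vinylmagnesium bromide, C=C[Mg]Br
Why: Weinreb ketone synthesis, in which the chelated adduct 5 survives until the cold acidic quench so that the Grignard reagent adds only once and the released N,O-dimethylhydroxylamine is protonated before it can add to the vinyl ketone, the stereocentre being untouched.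

Step 3
Reactants: 6 (S)-5,6-dimethylhepta-1,6-dien-3-one
Product: 7 (S)-3,4-dimethylcyclopent-2-en-1-one
Conditions: Grubbs II (3 mol %), CH2Cl2 (0.05 M), 40 °C
Reagents that add atoms: none
Why: Ring-closing metathesis of a vinyl ketone with a 1,1-disubstituted alkene is an established route to 3-substituted cyclopent-2-enones, is driven by loss of ethylene, and leaves the non-enolisable C4 stereocentre unchanged.

Step 4
Reactants: 8 (E)-but-2-enal; 9 tert-butyldimethylsilyl trifluoromethanesulfonate
Product: 10 (E)-1-(tert-butyldimethylsilyloxy)buta-1,3-diene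
Conditions: TBSOTf (1.05 equiv), Et3N (1.5 equiv), Et2O, 0 °C → rt; distillation
Reagents that add atoms: 9 tert-butyldimethylsilyl trifluoromethanesulfonate, CC(C)(C)[Si](C)(C)OS(=O)(=O)C(F)(F)F
Why: Soft enolisation of the enal (O-silylation then γ-deprotonation) is the standard preparation of 1-silyloxybuta-1,3-dienes and should give mainly the (E)-isomer, the only one that can adopt the s-cis conformation needed in step 5.

Step 5
Reactants: 7 (S)-3,4-dimethylcyclopent-2-en-1-one; 10 (E)-1-(tert-butyldimethylsilyloxy)buta-1,3-diene
Product: 11 cis-fused 7α-(tert-butyldimethylsilyloxy)-3β,3aβ-dimethyl-7aβ-H-2,3,3a,4,7,7a-hexahydro-1H-inden-1-one (indane numbering)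
Conditions: 10 (2.5 equiv), AlBr3/AlMe3 (5:1, 30 mol %), toluene–CH2Cl2, −20 → 0 °C; Et3N then aq NaHCO3
Reagents that add atoms: 10 (E)-1-(tert-butyldimethylsilyloxy)buta-1,3-diene, C=C/C=C/O[Si](C)(C)C(C)(C)C
Why: Lewis-acid-promoted Diels–Alder reaction of a β-substituted cycloalkenone with a silyloxydiene (the mixed aluminium system is the one used for hindered pairs), in which the unsubstituted diene terminus bonds to the enone β-carbon (ortho regiochemistry, placing OTBS next to the ring-fusion CH), the diene adds anti to the C4 methyl of 7 so that the two methyls end up cis on a cis-fused bicycle, and the endo transition state places the silyloxy group cis to the acyl bond (α), as needed for C9.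

Step 6
Reactants: 11 silyloxy hydrindenone; 12 dibromomethane
Product: 13 1-(dibromomethyl)-7α-(tert-butyldimethylsilyloxy)-3β,3aβ-dimethyl-7aβ-H-2,3,3a,4,7,7a-hexahydro-1H-inden-1-ol
Conditions: CH2Br2 (2.5 equiv), LDA (2.2 equiv, added last), THF, −78 °C; AcOH quench at −78 °C
Reagents that add atoms: 12 dibromomethane, BrCBr
Why: Dibromomethyllithium generated in the presence of the ketone adds to the cyclopentanone carbonyl faster than the amide base enolises it (first stage of the β-oxido carbenoid homologation), and the new carbinol centre may form as either epimer because it is destroyed in step 7.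

Step 7
Reactants: 13 dibromomethyl carbinol
Product: 16 9α-(tert-butyldimethylsilyloxy)-4β,5β-dimethyl-10β-H-decal-7-en-2-one (8-silyloxy-4,4a-dimethyl-3,4,4a,5,8,8a-hexahydronaphthalen-2(1H)-one), via β-oxido carbenoid 14 (not isolated), via lithium enolate 15 (not isolated)
Conditions: n-BuLi (2.3 equiv), THF, −78 °C (30 min) → −20 °C; AcOH/THF quench at −78 °C
Reagents that add atoms: none
Why: The first equivalent of n-BuLi forms the lithium alkoxide and the second effects Br/Li exchange to the β-oxido carbenoid 14, in which a ring C–C bond shifts to the carbenoid carbon as bromide leaves and gives the ring-enlarged lithium enolate 15 directly, the closest known reaction type being the dibromomethyllithium (β-oxido carbenoid) one-carbon ring expansion of cyclic ketones, a semipinacol-type homologation. No new ring is closed: the five-membered ring of the hydrindane is enlarged to the six-membered ring A by insertion of the carbenoid carbon (the future C1) between the carbonyl carbon and the ring-fusion methine. No stereocentre is created, and the migrating ring-fusion carbon keeps its configuration because the 1,2-shift is suprafacial, so the cis fusion set in step 5 is carried into the decalin as 10β-H. The step needs migration of the ring-fusion methine and not of the C2 methylene, since only that places the carbonyl between two CH2 groups; in β-oxido carbenoid rearrangements the more substituted α-carbon is reported to migrate preferentially (the opposite of Lewis-acid/diazoalkane homologations), and here a tertiary carbon competes with a secondary one. The inductive pull of the neighbouring silyloxy-bearing carbon lowers the migratory aptitude of the ring-fusion carbon and is the main uncertainty, the regioisomeric 1-decalone being the expected by-product. The enolate 15 is formed regiospecifically towards the new CH2 and is simply protonated, while the silyl ether, the ring-B alkene and the methyl-bearing centres should be inert to n-BuLi at −78 °C.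

Step 8
Reactants: 16 silyloxy decalenone; 17 ethylene glycol
Product: 18 2,2-ethylenedioxy ketal of 16 (9α-OTBS, 4β,5β-dimethyl, 10β-H, Δ7)
Conditions: ethylene glycol (5 equiv), PPTS (10 mol %), benzene, reflux, Dean–Stark
Reagents that add atoms: 17 ethylene glycol, OCCO
Why: Acid-catalysed dioxolane formation with azeotropic water removal is routine for an unhindered cyclohexanone, PPTS is mild enough to spare the secondary TBS ether and the alkene, and the ketal masks the ketone for the organometallic step 11.

Step 9
Reactants: 18 silyloxy ketal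
Product: 19 2,2-ethylenedioxy-4β,5β-dimethyl-10β-H-decal-7-en-9α-ol
Conditions: TBAF (1.5 equiv), THF, 0 °C → rt
Reagents that add atoms: none
Why: Fluoride cleavage of a secondary TBS ether is routine, is orthogonal to the dioxolane, and frees the allylic hydroxyl needed to direct step 10.

Step 10
Reactants: 19 allylic alcohol; 20 tert-butyl hydroperoxide
Product: 21 7α,8α-epoxy-2,2-ethylenedioxy-4β,5β-dimethyl-10β-H-decalin-9α-ol
Conditions: VO(acac)2 (3 mol %), t-BuOOH (1.5 equiv, in decane), CH2Cl2, 0 °C → rt
Reagents that add atoms: 20 tert-butyl hydroperoxide, CC(C)(C)OO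
Why: Vanadium-catalysed hydroxyl-directed epoxidation of a cyclic allylic alcohol delivers oxygen to the alkene face syn to the coordinating hydroxyl, so the epoxide should form on the α-face and fix the C8–O configuration.

Step 11
Reactants: 21 epoxy alcohol; 22 isopropenylmagnesium bromide
Product: 23 2,2-ethylenedioxy-7β-isopropenyl-4β,5β-dimethyl-10β-H-decalin-8α,9α-diol
Conditions: isopropenylMgBr (4 equiv), CuI (15 mol %), THF, −30 → 0 °C; aqueous work-up
Reagents that add atoms: 22 isopropenylmagnesium bromide, CC(=C)[Mg]Br
Why: Copper-catalysed Grignard opening of a cyclohexene oxide is anti and trans-diaxial (Fürst–Plattner), and attack at C7, the carbon remote from the electron-withdrawing C9 oxygen, avoids the chair required for C8 attack in which C4, O9 and the new C7 oxygen would all be syn-axial, so the isopropenyl group should enter C7 from the β-face and leave the 8α-hydroxyl.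

Step 12
Reactants: 23 diol; 24 acetic anhydride
Product: 25 8α-acetoxy-2,2-ethylenedioxy-7β-isopropenyl-4β,5β-dimethyl-10β-H-decalin-9α-ol
Conditions: Ac2O (1.2 equiv), pyridine, CH2Cl2, 0 °C → rt
Reagents that add atoms: 24 acetic anhydride, CC(=O)OC(C)=O
Why: Mild acylation of a cis-1,2-diol favours the equatorial hydroxyl, and here the C8 hydroxyl is equatorial whereas the axial C9 hydroxyl is syn-axial to C4 and flanked by the ring fusion, so one equivalent of anhydride should give the 8-monoacetate.

Step 13
Reactants: 25 hydroxy acetate; 26 (E)-2-methylbut-2-enoyl chloride (tigloyl chloride)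
Product: 27 8α-acetoxy-2,2-ethylenedioxy-7β-isopropenyl-4β,5β-dimethyl-10β-H-decalin-9α-yl (E)-2-methylbut-2-enoate
Conditions: tigloyl chloride (3 equiv), DMAP (0.5 equiv), pyridine (5 equiv), toluene, 70 °C
Reagents that add atoms: 26 tigloyl chloride, C/C=C(\C)C(Cl)=O
Why: DMAP-catalysed acylation with the acid chloride at elevated temperature is the usual way to esterify a hindered axial secondary alcohol, the (E)-2-methylbut-2-enoyl unit is the thermodynamically stable geometry so no isomerisation is expected, and the weak base pyridine should keep ketene formation and acetate migration slow.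

Step 14
Reactants: 27 ketal diester
Product: 28 target, 8α-acetoxy-9α-[(E)-2-methylbut-2-enoyloxy]-10βH-eremophil-11-en-2-one (CNP0204573.1)
Conditions: PPTS (0.3 equiv), acetone/H2O 10:1, 50 °C
Reagents that add atoms: water, O
Why: Mild aqueous acid hydrolyses the dioxolane of an unhindered cyclohexanone without cleaving the acetate or tiglate, isomerising the isopropenyl group or epimerising any centre, since both carbons α to the liberated ketone are CH2.

**Compound list**

1 | (E)-N-methoxy-N-methylbut-2-enamide | C/C=C/C(=O)N(C)OC | starting material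
2 | isopropenylboronic acid pinacol ester | CC(=C)B1OC(C)(C)C(C)(C)O1 | starting material
3 | (S)-N-methoxy-N,3,4-trimethylpent-4-enamide | CON(C)C(=O)C[C@H](C)C(C)=C | intermediate
4 | vinylmagnesium bromide | C=C[Mg]Br | starting material
5 | chelated tetrahedral adduct of 3 and 4 (bromomagnesium N-methoxy-N-methyl hemiaminal alkoxide) | C=CC(O[Mg]Br)(N(C)OC)C[C@H](C)C(C)=C | intermediate
6 | (S)-5,6-dimethylhepta-1,6-dien-3-one | C=CC(=O)C[C@H](C)C(C)=C | intermediate
7 | (S)-3,4-dimethylcyclopent-2-en-1-one | O=C1C[C@H](C)C(C)=C1 | intermediate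
8 | (E)-but-2-enal (crotonaldehyde) | C/C=C/C=O | starting material
9 | tert-butyldimethylsilyl trifluoromethanesulfonate | CC(C)(C)[Si](C)(C)OS(=O)(=O)C(F)(F)F | starting material
10 | (E)-1-(tert-butyldimethylsilyloxy)buta-1,3-diene | C=C/C=C/O[Si](C)(C)C(C)(C)C | intermediate
11 | cis-fused 7α-(tert-butyldimethylsilyloxy)-3β,3aβ-dimethyl-7aβ-H-2,3,3a,4,7,7a-hexahydro-1H-inden-1-one | CC(C)(C)[Si](C)(C)O[C@@H]1C=CC[C@@]2(C)[C@@H]1C(=O)C[C@@H]2C | intermediate
12 | dibromomethane | BrCBr | starting material
13 | 1-(dibromomethyl)-7α-(tert-butyldimethylsilyloxy)-3β,3aβ-dimethyl-7aβ-H-2,3,3a,4,7,7a-hexahydro-1H-inden-1-ol (carbinol centre undefined) | CC(C)(C)[Si](C)(C)O[C@@H]1C=CC[C@@]2(C)[C@@H]1C(O)(C(Br)Br)C[C@@H]2C | intermediate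
14 | β-oxido carbenoid (O-lithio, bromo(lithio)methyl derivative of 13) | CC(C)(C)[Si](C)(C)O[C@@H]1C=CC[C@@]2(C)[C@@H]1C(O[Li])(C([Li])Br)C[C@@H]2C | intermediate
15 | lithium enolate of 16 (enolate double bond C1=C2) | CC(C)(C)[Si](C)(C)O[C@@H]1C=CC[C@@]2(C)[C@@H]1C=C(O[Li])C[C@@H]2C | intermediate
16 | 9α-(tert-butyldimethylsilyloxy)-4β,5β-dimethyl-10β-H-decal-7-en-2-one | CC(C)(C)[Si](C)(C)O[C@@H]1C=CC[C@@]2(C)[C@@H]1CC(=O)C[C@@H]2C | intermediate
17 | ethylene glycol | OCCO | starting material
18 | 2,2-ethylenedioxy ketal of 16 | CC(C)(C)[Si](C)(C)O[C@@H]1C=CC[C@@]2(C)[C@@H]1CC3(OCCO3)C[C@@H]2C | intermediate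
19 | 2,2-ethylenedioxy-4β,5β-dimethyl-10β-H-decal-7-en-9α-ol | O[C@@H]1C=CC[C@@]2(C)[C@@H]1CC3(OCCO3)C[C@@H]2C | intermediate
20 | tert-butyl hydroperoxide | CC(C)(C)OO | starting material
21 | 7α,8α-epoxy-2,2-ethylenedioxy-4β,5β-dimethyl-10β-H-decalin-9α-ol | O[C@@H]1[C@@H]2O[C@@H]2C[C@@]3(C)[C@@H]1CC4(OCCO4)C[C@@H]3C | intermediate
22 | isopropenylmagnesium bromide | CC(=C)[Mg]Br | starting material
23 | 2,2-ethylenedioxy-7β-isopropenyl-4β,5β-dimethyl-10β-H-decalin-8α,9α-diol | C=C(C)[C@H]1C[C@@]2(C)[C@H](CC3(OCCO3)C[C@@H]2C)[C@H](O)[C@@H]1O | intermediate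
24 | acetic anhydride | CC(=O)OC(C)=O | starting material
25 | 8α-acetoxy-2,2-ethylenedioxy-7β-isopropenyl-4β,5β-dimethyl-10β-H-decalin-9α-ol | C=C(C)[C@H]1C[C@@]2(C)[C@H](CC3(OCCO3)C[C@@H]2C)[C@H](O)[C@@H]1OC(C)=O | intermediate
26 | (E)-2-methylbut-2-enoyl chloride (tigloyl chloride) | C/C=C(\C)C(Cl)=O | starting material
27 | 8α-acetoxy-2,2-ethylenedioxy-7β-isopropenyl-4β,5β-dimethyl-10β-H-decalin-9α-yl (E)-2-methylbut-2-enoate | C=C(C)[C@H]1C[C@@]2(C)[C@H](CC3(OCCO3)C[C@@H]2C)[C@H](OC(=O)/C(C)=C/C)[C@@H]1OC(C)=O | intermediate
28 | 8α-acetoxy-9α-[(E)-2-methylbut-2-enoyloxy]-10βH-eremophil-11-en-2-one (CNP0204573.1) | C=C(C)[C@H]1C[C@@]2(C)[C@H](CC(=O)C[C@@H]2C)[C@H](OC(=O)/C(C)=C/C)[C@@H]1OC(C)=O | target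

**Summary and risks**

Total steps: 14. Longest linear sequence: 13 (steps 1–3 and 5–14; step 4 prepares the diene).

Steps most likely to fail:

1. Step 5. The cycloaddition may be too slow at the fully substituted enone β-carbon, so that the Lewis acid degrades the silyl dienol ether, the reaction stops at an open-chain Mukaiyama–Michael adduct, or silanol is eliminated from the β-silyloxy ketone. Fallback, from 7 and back at 11: Hosomi–Sakurai conjugate allylation of 7 (allyltrimethylsilane, TiCl4, CH2Cl2, −78 °C; allyl enters anti to the C4 methyl and creates the quaternary centre) with interception of the titanium enolate by acrolein should give 3-allyl-2-(1-hydroxyallyl)-3,4-dimethylcyclopentanone F1, the required diastereomer being separated. Silylation (TBSOTf, 2,6-lutidine) should give its tert-butyldimethylsilyl ether F2. Ring-closing metathesis (Grubbs II) of the two cis-disposed alkene arms would then close the cyclohexene and return to 11.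

2. Step 7. The wrong α-carbon (the C2 methylene) may migrate, or the carbinolate may undergo O-to-O silyl transfer or the enolate may be butylated before the shift is complete. Fallback, from 11 and back at 16: kinetic enolisation at the C2 methylene and chlorination (LDA, −78 °C; TsCl) should give 2-chloro-7α-(tert-butyldimethylsilyloxy)-3β,3aβ-dimethyl-hexahydroinden-1-one F3. Homologation with trimethylsilyldiazomethane/BF3·OEt2 (protodesilylation on work-up), in which the chlorine-bearing carbon does not migrate, should give 3-chloro-9α-(tert-butyldimethylsilyloxy)-4β,5β-dimethyl-10β-H-decal-7-en-2-one F4. Zn/AcOH dechlorination would return to 16.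

3. Step 13. Acylation of the hindered axial C9 hydroxyl may be slow enough for the neighbouring acetate to migrate from O8 to O9, after which the freed equatorial O8 is acylated instead. Fallback, from 23 and back at 27: selective silylation of the equatorial hydroxyl (TESCl, imidazole) should give the 8-O-triethylsilyl ether F5. Forcing tigloylation (tigloyl chloride, DMAP, 70 °C), now without a migrating acyl group, should give the 8-O-triethylsilyl 9-tiglate F6. HF·pyridine should then give the 8-hydroxy 9-tiglate F7, and fast acetylation of the equatorial hydroxyl (Ac2O, pyridine) would return to 27.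

Further compounds
F1 | step 5 | 3-allyl-2-(1-hydroxyallyl)-3,4-dimethylcyclopentanone (allyl and hydroxyallyl arms cis, methyls cis) | C=CC[C@]1(C)[C@@H](C)CC(=O)[C@@H]1[C@H](O)C=C
F2 | step 5 | tert-butyldimethylsilyl ether of F1 | C=CC[C@]1(C)[C@@H](C)CC(=O)[C@@H]1[C@H](O[Si](C)(C)C(C)(C)C)C=C
F3 | step 7 | 2-chloro-7α-(tert-butyldimethylsilyloxy)-3β,3aβ-dimethyl-7aβ-H-2,3,3a,4,7,7a-hexahydro-1H-inden-1-one | CC(C)(C)[Si](C)(C)O[C@@H]1C=CC[C@@]2(C)[C@@H]1C(=O)C(Cl)[C@@H]2C
F4 | step 7 | 3-chloro-9α-(tert-butyldimethylsilyloxy)-4β,5β-dimethyl-10β-H-decal-7-en-2-one | CC(C)(C)[Si](C)(C)O[C@@H]1C=CC[C@@]2(C)[C@@H]1CC(=O)C(Cl)[C@@H]2C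
F5 | step 13 | 2,2-ethylenedioxy-7β-isopropenyl-4β,5β-dimethyl-8α-(triethylsilyloxy)-10β-H-decalin-9α-ol | C=C(C)[C@H]1C[C@@]2(C)[C@H](CC3(OCCO3)C[C@@H]2C)[C@H](O)[C@@H]1O[Si](CC)(CC)CC
F6 | step 13 | 2,2-ethylenedioxy-7β-isopropenyl-4β,5β-dimethyl-8α-(triethylsilyloxy)-10β-H-decalin-9α-yl (E)-2-methylbut-2-enoate | C=C(C)[C@H]1C[C@@]2(C)[C@H](CC3(OCCO3)C[C@@H]2C)[C@H](OC(=O)/C(C)=C/C)[C@@H]1O[Si](CC)(CC)CC
F7 | step 13 | 2,2-ethylenedioxy-8α-hydroxy-7β-isopropenyl-4β,5β-dimethyl-10β-H-decalin-9α-yl (E)-2-methylbut-2-enoate | C=C(C)[C@H]1C[C@@]2(C)[C@H](CC3(OCCO3)C[C@@H]2C)[C@H](OC(=O)/C(C)=C/C)[C@@H]1O
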